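# Proposed synthesis of (5R)-1-(3,4-dihydroxy-5-methoxyphenyl)-5-hydroxy-7-(4-hydroxy-3-methoxyphenyl)heptan-3-one

## Structural features

The target is a linear diarylheptanoid: an unbranched seven-carbon chain with ring B (3,4-dihydroxy-5-methoxyphenyl) on C1 and ring A (4-hydroxy-3-methoxyphenyl) on C7, and no ring other than the two arenes. C3 is a ketone and C5 a secondary alcohol, so the core is a β-hydroxy ketone. C5 (R) is the only stereocentre and has no stereogenic neighbour, so its configuration must come from a reagent or catalyst. The fragile parts are the β-hydroxy ketone (loss of water to the C4=C5 enone under acid, base or heat; retro-aldol cleavage under base) and the free catechol of ring B, which air oxidises, fastest in base. The real difficulty is that C5 lies between C4H2 and C6H2, two unbranched methylenes of almost equal size, so a saturated C5 ketone offers a chiral reductant no handle. A free C3/C5 diketone would also be an enolised 1,3-dicarbonyl. The key step uses a temporary C6≡C7 triple bond conjugated to ring A: the C6 flank of the C5 carbonyl becomes a linear π system, the C4 flank stays sp3, and C3 is silenced as a 1,3-dioxolane. The three phenols travel as benzyl ethers, which leave in the same hydrogenation that saturates C6–C7.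

## Logic of the disconnections

16 from 15: the two C3–O bonds of the dioxolane are restored in the backward sense. The β-hydroxy ketone is the most fragile array of 16 and should exist only in the last flask. The gain is that every earlier step handles a ketal that cannot enolise, eliminate or form a 1,3-dicarbonyl. The forward step needs an acid mild enough to open the ketal of 15 without dehydrating C4–C5, with air excluded.

15 from 14: no skeletal bond is cut; four hydrogens are removed from C6/C7 and three O–benzyl bonds are restored. One hydrogenation does both jobs, so the benzyl ethers cost no step of their own. The gain is the alkyne that makes the two sides of C5 different. The forward step must saturate C6≡C7 without hydrogenolysis of the C5–O bond or isomerisation of the intermediate allylic alcohol.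

14 from 13: the C5–H bond is cut. This is the only place where chirality enters, and it reduces the stereochemical problem to an achiral ynone. The forward step needs catalyst-controlled choice of the carbonyl face, no attack on the triple bond, and a medium without base because of the β-ketal.

13 from 9 and 11 (through 12): the C5–C6 bond between the acyl carbon and the alkyne terminus is cut. This is the most convergent cut, giving two halves of similar size with one ring each and natural acetylide/acyl polarity. The forward step must stop after one addition and must not deprotonate C4.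

11 from 10: the terminal alkyne carbon C6 is removed from C7. The gain is a commercial aldehyde that already carries ring A with its phenol benzylated. The forward step is a one-carbon homologation under conditions that leave the benzyl ether alone.

9 from 8 from 7: only functional groups change, namely the amide C–N bond from the ester C–O bond and the two ketal C–O bonds from the C3 carbonyl. The ketal has to be in place before any strongly basic nucleophile meets the 1,3-dicarbonyl, and the ester is what the preceding C–C bond formation delivers. The forward steps need ketalisation without loss of the ester and amidation without enolisation at C4.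

7 from 4 and 5 (through 6): the C1–C2 bond is cut. 5 supplies C2 to C5 with both oxygens already at the right oxidation level, and 4 supplies ring B with C1. The forward step must alkylate at the terminal carbon of 5 and not at the central one, which the doubly deprotonated form 6 ensures.

4 from 3 from 2 from 1: the C1–Br bond, one C1–H bond and the two O–benzyl bonds are cut in turn. This turns a commercial aldehyde into a benzylic electrophile with the catechol masked. The forward steps need complete bis-benzylation with air excluded and prompt use of the electron-rich bromide.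

## Other disconnections considered

Alternative 1: The cut is the bond between ring B and C1, with C1–C2–C3 hidden in a cyclopropanol.
- **Forward step:** the cyclopropanol 1-[(2R)-4-[4-(benzyloxy)-3-methoxyphenyl]-2-[(tert-butyldimethylsilyl)oxy]butyl]cyclopropan-1-ol A2 and the aryl bromide 1,2-bis(benzyloxy)-5-bromo-3-methoxybenzene A3 would couple under Pd(OAc)2, a bulky biaryl phosphine and Cs2CO3. Zerovalent palladium inserts into the C–Br bond of A3, the hydroxyl of A2 binds as an alkoxide, β-carbon elimination opens the three-membered ring to a palladium homoenolate, and reductive elimination forms the aryl–C1 bond. The product is (R)-7-[4-(benzyloxy)-3-methoxyphenyl]-1-[3,4-bis(benzyloxy)-5-methoxyphenyl]-5-[(tert-butyldimethylsilyl)oxy]heptan-3-one A1.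
- **In favour:** the C3 carbonyl appears in the bond-forming step, so no ketal and no alkyne are carried. The stereocentre is made on the small fragment A2, where its purity can be checked before the coupling.
- **Against:** the homoenolate can lose a β-hydride to give a vinyl ketone. A1 is a β-silyloxy ketone exposed to warm carbonate and can eliminate silanolate to the enone, which erases C5. The electron-rich A3 should add slowly to zerovalent palladium. A2 still needs a separate asymmetric step and a titanium-mediated cyclopropanation upstream.
- **Comparison, structure:** both plans give the 1,3-oxygen pattern, but this one exposes the β-oxygenated ketone to base, whereas the chosen plan keeps C3 ketalised through every basic step.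
- **Comparison, mechanism:** an inner-sphere palladium cycle with stoichiometric base stands against an outer-sphere hydride transfer in a neutral medium.
- **Comparison, step economy:** the count is estimated to be about equal. The alternative is the better one in that it needs no ketal at C3 and no reduction of an alkyne.

Alternative 2: The cut is C3–C4.
- **Forward step:** the dithiane 2-{2-[3,4-bis(benzyloxy)-5-methoxyphenyl]ethyl}-1,3-dithiane A5 would be lithiated at its C2 (n-BuLi, THF, HMPA), and the carbanion of A5 would open the epoxide (R)-2-{2-[4-(benzyloxy)-3-methoxyphenyl]ethyl}oxirane A6 at its CH2 carbon by SN2. The product is (R)-4-[4-(benzyloxy)-3-methoxyphenyl]-1-(2-{2-[3,4-bis(benzyloxy)-5-methoxyphenyl]ethyl}-1,3-dithian-2-yl)butan-2-ol A4.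
- **In favour:** C5 is not touched in the C–C bond formation, and A6 can be obtained almost enantiopure by hydrolytic kinetic resolution with a chiral (salen)Co(OAc) complex of trivalent cobalt. The dithiane ring of A5 is both nucleophile and ketone mask, so the mask does useful work.
- **Against:** the resolution throws away at least half of the racemate of A6, and HMPA is a hazard. A5 has to be built from ring B by a chain extension and a thioacetalisation with a malodorous dithiol. The thioketal of A4 must be removed with soft electrophiles or oxidants (MeI/CaCO3, PhI(OCOCF3)2 or Hg(ClO4)2) beside three electron-rich arenes. It must go before the hydrogenolysis because sulfur poisons Pd/C, so the β-hydroxy ketone is exposed one step earlier.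
- **Comparison, structure:** the same oxidation pattern is reached with an S,S-acetal at C3 in place of the O,O-acetal.
- **Comparison, mechanism:** a stoichiometric carbanion substitution stands against a catalytic hydride transfer.
- **Comparison, step economy:** A5 and A6 each need several steps, so the count is estimated to be equal or slightly longer. On optical purity and certainty of configuration at C5 the alternative is the better plan. On atom economy, reagent safety and ease of unmasking it is the weaker one.

Alternative 3: The cut is C5–C6, with the stereocentre made in the same step.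
- **Forward step:** the dialkylzinc bis{2-[4-(benzyloxy)-3-methoxyphenyl]ethyl}zinc A9 would add to the aldehyde 2-(2-{2-[3,4-bis(benzyloxy)-5-methoxyphenyl]ethyl}-1,3-dioxolan-2-yl)acetaldehyde A8 under Ti(OiPr)4 and a chiral trans-1,2-bis(trifluoromethanesulfonamido)cyclohexane. The product is (R)-4-[4-(benzyloxy)-3-methoxyphenyl]-1-(2-{2-[3,4-bis(benzyloxy)-5-methoxyphenyl]ethyl}-1,3-dioxolan-2-yl)butan-2-ol A7.
- **In favour:** bond and stereocentre form together. A7 is the saturated form of 14, so only hydrogenolysis and ketal hydrolysis remain and no propargylic or allylic C–O bond ever meets palladium. A8 is one reduction away from 8.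
- **Against:** only one of the two alkyl groups of A9 is transferred and an excess is normally needed, which wastes the ring A fragment at the convergent step. A9 has to be made in several steps with pyrophoric Et2Zn. A8 is an unbranched, enolisable aldehyde whose β-ketal oxygens can bind the stoichiometric titanium Lewis acid, compete with the chiral ligand, or be lost by β-elimination.
- **Comparison, structure:** both plans set C5 next to a ketal-masked C3 and share the endgame.
- **Comparison, mechanism:** here the aldehyde A8 must bind to titanium, so the ketal can interfere. In the chosen plan the ketone never binds to ruthenium.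
- **Comparison, step economy:** the sequence after the key step is one operation simpler, but the ring A arm leading to A9 is longer than the one-step alkyne synthesis, so the totals are estimated to be about equal. Forming the C–C bond and the stereocentre at once is a point on which the alternative is the better plan.

Key step: step 9

Assumption: the chloride complex RuCl(p-cymene)[(S,S)-TsDPEN] does not enter the catalytic cycle without base, and base is unwelcome next to the β-ketal. The isolated 16-electron amide Ru(p-cymene)[(S,S)-TsNCHPhCHPhNH] is therefore used. The (S,S) ligand is taken to give the (S)-propargylic alcohol, the sense in which this catalyst family reduces other alkynyl ketones.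

## Steps

Step 1
Reactants: 1 3,4-dihydroxy-5-methoxybenzaldehyde
Product: 2 3,4-bis(benzyloxy)-5-methoxybenzaldehyde
Conditions: BnBr, K2CO3, DMF, 60 °C, under argon
Reagents that add atoms: benzyl bromide, BrCc1ccccc1
Why: Williamson ether synthesis; both phenoxides are alkylated by the reactive benzylic bromide, and excluding air protects the catechol until it is capped.

Step 2
Reactants: 2 3,4-bis(benzyloxy)-5-methoxybenzaldehyde
Product: 3 [3,4-bis(benzyloxy)-5-methoxyphenyl]methanol
Conditions: NaBH4, MeOH/THF, 0 °C
Reagents that add atoms: none
Why: Borohydride reduction of an aryl aldehyde; benzyl and methyl ethers are inert to it.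

Step 3
Reactants: 3 [3,4-bis(benzyloxy)-5-methoxyphenyl]methanol
Product: 4 1,2-bis(benzyloxy)-5-(bromomethyl)-3-methoxybenzene
Conditions: PBr3, Et2O, 0 °C; used without storage
Reagents that add atoms: phosphorus tribromide, BrP(Br)Br
Why: Conversion of a benzylic alcohol into the bromide through the phosphite ester and bromide displacement; the low temperature and immediate use answer the lability of an electron-rich benzylic bromide.

Step 4
Reactants: 5 ethyl acetoacetate; 4 1,2-bis(benzyloxy)-5-(bromomethyl)-3-methoxybenzene
Product: 7 ethyl 5-[3,4-bis(benzyloxy)-5-methoxyphenyl]-3-oxopentanoate, via ethyl acetoacetate sodium lithium dianion 6 (not isolated)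
Conditions: NaH, THF, 0 °C; n-BuLi, 0 °C; then 4, 0 °C to rt; aq NH4Cl
Reagents that add atoms: none
Why: γ-Alkylation of an acetoacetate dianion (Weiler alkylation); the second, less stabilised carbanion at the terminal carbon is the more nucleophilic site and attacks the benzylic bromide by SN2, forming the C1–C2 bond.

Step 5
Reactants: 7 ethyl 5-[3,4-bis(benzyloxy)-5-methoxyphenyl]-3-oxopentanoate
Product: 8 ethyl 2-(2-{2-[3,4-bis(benzyloxy)-5-methoxyphenyl]ethyl}-1,3-dioxolan-2-yl)acetate
Conditions: HOCH2CH2OH, p-TsOH·H2O (cat.), toluene, reflux, Dean–Stark
Reagents that add atoms: ethylene glycol, OCCO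
Why: Acid-catalysed ketalisation with azeotropic removal of water, the standard protection of the ketone of a β-keto ester; aryl benzyl ethers tolerate catalytic sulfonic acid.

Step 6
Reactants: 8 ethyl 2-(2-{2-[3,4-bis(benzyloxy)-5-methoxyphenyl]ethyl}-1,3-dioxolan-2-yl)acetate
Product: 9 2-(2-{2-[3,4-bis(benzyloxy)-5-methoxyphenyl]ethyl}-1,3-dioxolan-2-yl)-N-methoxy-N-methylacetamide
Conditions: MeNHOMe·HCl, i-PrMgCl, THF, −20 to 0 °C
Reagents that add atoms: N,O-dimethylhydroxylamine hydrochloride, CNOC.Cl
Why: Direct ester-to-Weinreb-amide aminolysis by the magnesium amide made in the flask; this amide is a good nucleophile but a weak base, so the C4 methylene next to the ketal is not enolised.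

Step 7
Reactants: 10 4-(benzyloxy)-3-methoxybenzaldehyde
Product: 11 1-(benzyloxy)-4-ethynyl-2-methoxybenzene
Conditions: dimethyl (1-diazo-2-oxopropyl)phosphonate, K2CO3, MeOH, rt
Reagents that add atoms: dimethyl (1-diazo-2-oxopropyl)phosphonate, CC(=O)C(=[N+]=[N-])P(=O)(OC)OC
Why: Seyferth–Gilbert homologation in the Ohira–Bestmann form; methanolysis releases the diazomethylphosphonate anion, which olefinates the aldehyde, and the diazoalkene loses N2 and rearranges by 1,2-shift to the terminal alkyne under conditions harmless to the benzyl ether.

Step 8
Reactants: 11 1-(benzyloxy)-4-ethynyl-2-methoxybenzene; 9 2-(2-{2-[3,4-bis(benzyloxy)-5-methoxyphenyl]ethyl}-1,3-dioxolan-2-yl)-N-methoxy-N-methylacetamide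
Product: 13 4-[4-(benzyloxy)-3-methoxyphenyl]-1-(2-{2-[3,4-bis(benzyloxy)-5-methoxyphenyl]ethyl}-1,3-dioxolan-2-yl)but-3-yn-2-one, via lithium [4-(benzyloxy)-3-methoxyphenyl]ethynide 12 (not isolated)
Conditions: n-BuLi, THF, −78 °C; then 9, −78 to 0 °C; poured into cold aq NH4Cl
Reagents that add atoms: none
Why: Weinreb ketone synthesis with a lithium acetylide; the five-membered lithium chelate of the tetrahedral adduct survives until the quench, so only one acetylide adds, and the cold acidic quench protonates the released amine before it can add to the ynone.

Step 9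
Reactants: 13 4-[4-(benzyloxy)-3-methoxyphenyl]-1-(2-{2-[3,4-bis(benzyloxy)-5-methoxyphenyl]ethyl}-1,3-dioxolan-2-yl)but-3-yn-2-one
Product: 14 (2S)-4-[4-(benzyloxy)-3-methoxyphenyl]-1-(2-{2-[3,4-bis(benzyloxy)-5-methoxyphenyl]ethyl}-1,3-dioxolan-2-yl)but-3-yn-2-ol
Conditions: Ru(p-cymene)[(S,S)-TsNCHPhCHPhNH] (1 mol %), i-PrOH (CH2Cl2 as co-solvent if solubility requires), rt, no base
Reagents that add atoms: none
Why: This is a Noyori asymmetric transfer hydrogenation of an α,β-acetylenic ketone by a divalent ruthenium arene complex of a monosulfonylated 1,2-diamine. The 16-electron amide dehydrogenates isopropanol to the 18-electron Ru–H/N–H species, which passes hydride to C5 and the N–H proton to the carbonyl oxygen through a six-membered transition state in the outer sphere, the ketone never binding to the metal. No ring is closed and no skeletal bond is formed. The C5 stereocentre is under catalyst control: the (S,S) diamine fixes the chirality at ruthenium, and the C6≡C7 π flank takes the place an aryl group takes in aryl alkyl ketone reductions, so hydride should arrive on the face that gives the (S)-carbinol. The step needs enantioface selectivity, which the contrast between the linear sp flank at C6 and the sp3 C4H2–dioxolane flank secures. It also needs chemoselectivity for C=O over C≡C, which follows because the polar Ru–H/N–H pair adds only to a polarised double bond. The base-free medium leaves the β-ketal and the acidic C4 methylene alone. The equilibrium should lie on the product side because an alkynyl carbinol is a much poorer hydride donor than isopropanol, which also guards the optical purity against reversal.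

Step 10
Reactants: 14 (2S)-4-[4-(benzyloxy)-3-methoxyphenyl]-1-(2-{2-[3,4-bis(benzyloxy)-5-methoxyphenyl]ethyl}-1,3-dioxolan-2-yl)but-3-yn-2-ol
Product: 15 5-[2-(2-{(2R)-2-hydroxy-4-(4-hydroxy-3-methoxyphenyl)butyl}-1,3-dioxolan-2-yl)ethyl]-3-methoxybenzene-1,2-diol
Conditions: H2 (1 atm), Pd/C (10 %), EtOAc/MeOH, rt; filtered under argon
Reagents that add atoms: none
Why: Heterogeneous hydrogenation saturates C6≡C7 and hydrogenolyses the three benzyl ethers in one operation; C5 is not touched, and its descriptor changes from S to R only because C6 falls below C4 in priority once the triple bond is gone.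

Step 11
Reactants: 15 5-[2-(2-{(2R)-2-hydroxy-4-(4-hydroxy-3-methoxyphenyl)butyl}-1,3-dioxolan-2-yl)ethyl]-3-methoxybenzene-1,2-diol
Product: 16 (5R)-1-(3,4-dihydroxy-5-methoxyphenyl)-5-hydroxy-7-(4-hydroxy-3-methoxyphenyl)heptan-3-one
Conditions: PPTS, acetone/H2O (9:1), 40 °C, under argon
Reagents that add atoms: water, O
Why: Acid-catalysed ketal hydrolysis through the oxocarbenium ion, water supplying the carbonyl oxygen and its large excess driving the equilibrium; the weakly acidic pyridinium salt and moderate temperature are chosen so that the β-hydroxy ketone does not lose water, and argon protects the catechol.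

## Compound list

1 | 3,4-dihydroxy-5-methoxybenzaldehyde | COc1cc(C=O)cc(O)c1O | starting material
2 | 3,4-bis(benzyloxy)-5-methoxybenzaldehyde | COc1cc(C=O)cc(OCc2ccccc2)c1OCc1ccccc1 | intermediate
3 | [3,4-bis(benzyloxy)-5-methoxyphenyl]methanol | COc1cc(CO)cc(OCc2ccccc2)c1OCc1ccccc1 | intermediate
4 | 1,2-bis(benzyloxy)-5-(bromomethyl)-3-methoxybenzene | COc1cc(CBr)cc(OCc2ccccc2)c1OCc1ccccc1 | intermediate
5 | ethyl acetoacetate | CCOC(=O)CC(C)=O | starting material
6 | ethyl acetoacetate sodium lithium dianion (dienolate, not isolated) | [Na+].[Li+].C=C([O-])C=C([O-])OCC | intermediate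
7 | ethyl 5-[3,4-bis(benzyloxy)-5-methoxyphenyl]-3-oxopentanoate | CCOC(=O)CC(=O)CCc1cc(OC)c(OCc2ccccc2)c(OCc2ccccc2)c1 | intermediate
8 | ethyl 2-(2-{2-[3,4-bis(benzyloxy)-5-methoxyphenyl]ethyl}-1,3-dioxolan-2-yl)acetate | CCOC(=O)CC1(CCc2cc(OC)c(OCc3ccccc3)c(OCc3ccccc3)c2)OCCO1 | intermediate
9 | 2-(2-{2-[3,4-bis(benzyloxy)-5-methoxyphenyl]ethyl}-1,3-dioxolan-2-yl)-N-methoxy-N-methylacetamide | CON(C)C(=O)CC1(CCc2cc(OC)c(OCc3ccccc3)c(OCc3ccccc3)c2)OCCO1 | intermediate
10 | 4-(benzyloxy)-3-methoxybenzaldehyde | COc1cc(C=O)ccc1OCc1ccccc1 | starting material
11 | 1-(benzyloxy)-4-ethynyl-2-methoxybenzene | COc1cc(C#C)ccc1OCc1ccccc1 | intermediate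
12 | lithium [4-(benzyloxy)-3-methoxyphenyl]ethynide (not isolated) | [Li]C#Cc1ccc(OCc2ccccc2)c(OC)c1 | intermediate
13 | 4-[4-(benzyloxy)-3-methoxyphenyl]-1-(2-{2-[3,4-bis(benzyloxy)-5-methoxyphenyl]ethyl}-1,3-dioxolan-2-yl)but-3-yn-2-one | COc1cc(C#CC(=O)CC2(CCc3cc(OCc4ccccc4)c(OCc4ccccc4)c(OC)c3)OCCO2)ccc1OCc1ccccc1 | intermediate
14 | (2S)-4-[4-(benzyloxy)-3-methoxyphenyl]-1-(2-{2-[3,4-bis(benzyloxy)-5-methoxyphenyl]ethyl}-1,3-dioxolan-2-yl)but-3-yn-2-ol | COc1cc(C#C[C@@H](O)CC2(CCc3cc(OCc4ccccc4)c(OCc4ccccc4)c(OC)c3)OCCO2)ccc1OCc1ccccc1 | intermediate
15 | 5-[2-(2-{(2R)-2-hydroxy-4-(4-hydroxy-3-methoxyphenyl)butyl}-1,3-dioxolan-2-yl)ethyl]-3-methoxybenzene-1,2-diol | COc1cc(CC[C@@H](O)CC2(CCc3cc(O)c(O)c(OC)c3)OCCO2)ccc1O | intermediate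
16 | (5R)-1-(3,4-dihydroxy-5-methoxyphenyl)-5-hydroxy-7-(4-hydroxy-3-methoxyphenyl)heptan-3-one | COc1cc(CC[C@@H](O)CC(=O)CCc2cc(O)c(O)c(OC)c2)ccc1O | target

## Step count and least certain steps

Total step count: 11. Longest linear sequence: 10 steps (steps 1 to 6 and 8 to 11, from 1). Step 7 is the one-step side branch from 10.

**Step 9 (key step).**
- **Risk:** face selection may be poorer than for simple alkyl ynones, because the C4 flank carries a bulky quaternary ketal carbon that could compete with the slim alkynyl flank for the same quadrant. Turnover may be slow because the large, lipophilic substrate dissolves poorly in isopropanol.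
- **Fallback:** stoichiometric borane reduction under oxazaborolidine control. Setting out from 13, catecholborane and (S)-2-methyl-CBS-oxazaborolidine in CH2Cl2 at −78 °C would be used. The enantiomer of the oxazaborolidine is chosen on the usual model with the alkynyl group taken as the smaller substituent, and the sense of induction would have to be confirmed on the product. Here the carbonyl is activated on boron and not reduced in the outer sphere of a metal. The sequence comes back at 14 with no new compound.

**Step 4.**
- **Risk:** incomplete second deprotonation leads to alkylation at the central carbon or on oxygen and to double alkylation. The electron-rich bromide 4 can also decompose by ionisation and self-alkylation before it is consumed.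
- **Fallback:** a route without a benzylic halide, setting out from 2. Claisen–Schmidt condensation with acetone (aq NaOH) would give (E)-4-[3,4-bis(benzyloxy)-5-methoxyphenyl]but-3-en-2-one F1. Conjugate reduction with catalytic [(Ph3P)CuH]6 and a silane, which spares benzyl ethers, would give 4-[3,4-bis(benzyloxy)-5-methoxyphenyl]butan-2-one F2. Claisen acylation at the methyl group with NaH and diethyl carbonate in THF comes back to the route at 7.

**Step 8.**
- **Risk:** the acetylide may act as a base at C4 of 9, followed by opening of the dioxolane by β-elimination. The liberated N,O-dimethylhydroxylamine may add in conjugate fashion to the ynone during warming or work-up.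
- **Fallback:** the aldehyde oxidation level, setting out from 9 (with 11). Reduction with i-Bu2AlH in THF at −78 °C would give 2-(2-{2-[3,4-bis(benzyloxy)-5-methoxyphenyl]ethyl}-1,3-dioxolan-2-yl)acetaldehyde F3. Addition of 12 at −78 °C would give racemic 4-[4-(benzyloxy)-3-methoxyphenyl]-1-(2-{2-[3,4-bis(benzyloxy)-5-methoxyphenyl]ethyl}-1,3-dioxolan-2-yl)but-3-yn-2-ol F4. Oxidation with MnO2 in CH2Cl2 comes back at 13.

**Step 10.**
- **Risk:** at the half-reduced stage the C5–O bond is allylic to a styrene, so hydrogenolysis of that bond or palladium-mediated isomerisation of the allylic alcohol to a saturated ketone can compete with simple saturation. Debenzylation may also stall on the partly deprotected material.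
- **Fallback:** separate the two events, setting out from 14. Metal-free diimide reduction (2-nitrobenzenesulfonohydrazide, Et3N, THF, rt) cannot cleave C–O bonds and would give (2R)-4-[4-(benzyloxy)-3-methoxyphenyl]-1-(2-{2-[3,4-bis(benzyloxy)-5-methoxyphenyl]ethyl}-1,3-dioxolan-2-yl)butan-2-ol F5, the same compound as A7. Hydrogenolysis of its benzyl ethers (H2, Pd/C, EtOAc/MeOH) comes back at 15.

**Step 11.**
- **Risk:** acid-promoted loss of water from the β-hydroxy ketone to the C4=C5 enone, made worse by oxidative darkening of the free catechol if the hydrolysis is slow.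
- **Fallback:** move the acid step to the benzyl-protected stage, setting out from 14. Diimide reduction as above would give (2R)-4-[4-(benzyloxy)-3-methoxyphenyl]-1-(2-{2-[3,4-bis(benzyloxy)-5-methoxyphenyl]ethyl}-1,3-dioxolan-2-yl)butan-2-ol F5. PPTS in wet acetone would then give (5R)-7-[4-(benzyloxy)-3-methoxyphenyl]-1-[3,4-bis(benzyloxy)-5-methoxyphenyl]-5-hydroxyheptan-3-one F6, a robust compound from which any enone can be separated. A final neutral hydrogenolysis (H2, Pd/C, EtOAc) comes back at 16.

## Further compounds

F0 | step 9 | none | none
F1 | step 4 | (E)-4-[3,4-bis(benzyloxy)-5-methoxyphenyl]but-3-en-2-one | COc1cc(/C=C/C(C)=O)cc(OCc2ccccc2)c1OCc1ccccc1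
F2 | step 4 | 4-[3,4-bis(benzyloxy)-5-methoxyphenyl]butan-2-one | COc1cc(CCC(C)=O)cc(OCc2ccccc2)c1OCc1ccccc1
F3 | step 8 | 2-(2-{2-[3,4-bis(benzyloxy)-5-methoxyphenyl]ethyl}-1,3-dioxolan-2-yl)acetaldehyde | COc1cc(CCC2(CC=O)OCCO2)cc(OCc2ccccc2)c1OCc1ccccc1
F4 | step 8 | racemic 4-[4-(benzyloxy)-3-methoxyphenyl]-1-(2-{2-[3,4-bis(benzyloxy)-5-methoxyphenyl]ethyl}-1,3-dioxolan-2-yl)but-3-yn-2-ol | COc1cc(C#CC(O)CC2(CCc3cc(OCc4ccccc4)c(OCc4ccccc4)c(OC)c3)OCCO2)ccc1OCc1ccccc1
F5 | step 10 | (2R)-4-[4-(benzyloxy)-3-methoxyphenyl]-1-(2-{2-[3,4-bis(benzyloxy)-5-methoxyphenyl]ethyl}-1,3-dioxolan-2-yl)butan-2-ol | COc1cc(CC[C@@H](O)CC2(CCc3cc(OCc4ccccc4)c(OCc4ccccc4)c(OC)c3)OCCO2)ccc1OCc1ccccc1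
F6 | step 11 | (5R)-7-[4-(benzyloxy)-3-methoxyphenyl]-1-[3,4-bis(benzyloxy)-5-methoxyphenyl]-5-hydroxyheptan-3-one | COc1cc(CC[C@@H](O)CC(=O)CCc2cc(OCc3ccccc3)c(OCc3ccccc3)c(OC)c2)ccc1OCc1ccccc1
A1 | alternative 1 | (R)-7-[4-(benzyloxy)-3-methoxyphenyl]-1-[3,4-bis(benzyloxy)-5-methoxyphenyl]-5-[(tert-butyldimethylsilyl)oxy]heptan-3-one | COc1cc(CC[C@@H](O[Si](C)(C)C(C)(C)C)CC(=O)CCc2cc(OCc3ccccc3)c(OCc3ccccc3)c(OC)c2)ccc1OCc1ccccc1
A2 | alternative 1 | 1-[(2R)-4-[4-(benzyloxy)-3-methoxyphenyl]-2-[(tert-butyldimethylsilyl)oxy]butyl]cyclopropan-1-ol | COc1cc(CC[C@@H](O[Si](C)(C)C(C)(C)C)CC2(O)CC2)ccc1OCc1ccccc1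
A3 | alternative 1 | 1,2-bis(benzyloxy)-5-bromo-3-methoxybenzene | COc1cc(Br)cc(OCc2ccccc2)c1OCc1ccccc1
A4 | alternative 2 | (R)-4-[4-(benzyloxy)-3-methoxyphenyl]-1-(2-{2-[3,4-bis(benzyloxy)-5-methoxyphenyl]ethyl}-1,3-dithian-2-yl)butan-2-ol | COc1cc(CC[C@@H](O)CC2(CCc3cc(OCc4ccccc4)c(OCc4ccccc4)c(OC)c3)SCCCS2)ccc1OCc1ccccc1
A5 | alternative 2 | 2-{2-[3,4-bis(benzyloxy)-5-methoxyphenyl]ethyl}-1,3-dithiane | COc1cc(CCC2SCCCS2)cc(OCc2ccccc2)c1OCc1ccccc1
A6 | alternative 2 | (R)-2-{2-[4-(benzyloxy)-3-methoxyphenyl]ethyl}oxirane | COc1cc(CC[C@@H]2CO2)ccc1OCc1ccccc1
A7 | alternative 3 | (R)-4-[4-(benzyloxy)-3-methoxyphenyl]-1-(2-{2-[3,4-bis(benzyloxy)-5-methoxyphenyl]ethyl}-1,3-dioxolan-2-yl)butan-2-ol | COc1cc(CC[C@@H](O)CC2(CCc3cc(OCc4ccccc4)c(OCc4ccccc4)c(OC)c3)OCCO2)ccc1OCc1ccccc1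
A8 | alternative 3 | 2-(2-{2-[3,4-bis(benzyloxy)-5-methoxyphenyl]ethyl}-1,3-dioxolan-2-yl)acetaldehyde | COc1cc(CCC2(CC=O)OCCO2)cc(OCc2ccccc2)c1OCc1ccccc1
A9 | alternative 3 | bis{2-[4-(benzyloxy)-3-methoxyphenyl]ethyl}zinc | COc1cc(CC[Zn]CCc2ccc(OCc3ccccc3)c(OC)c2)ccc1OCc1ccccc1
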